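Slowness can be measured before anything is fitted: the oak flask at 0.20 µM of enzyme needs 8.00 min for 75.7% product, the alder flask at 0.13 µM needs 15.0 min for 77.1%.

| setting | oak | alder | larch | south-west | south | north-west |
|---|---|---|---|---|---|---|
| substrate | 0.020 M | 0.020 M | 0.020 M | 0.020 M | 0.020 M | 0.020 M (fed, over 20.0 min) |
| enzyme | 0.20 µM | 0.13 µM | 0.30 µM | 0.20 µM | 0.20 µM | 0.20 µM |
| remark | run made earlier | run made earlier | run made earlier | a closed flask charged with all of it at once and left for 20 min | a single well-mixed tank run continuously and read at steady state, 20 min in it on average | all but substrate at the start; substrate goes in evenly over 20.0 min, the run ends at 20 min |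
| time |  |  |  | 20 min |  | 20 min |

- oak (time / min: product / %, substrate / %): 1.50: 15.9, 81.8; 2.50: 28.2, 72.0; 4.00: 44.6, 56.3; 8.00: 75.7, 25.6; 12.0: 91.7, 8.7; 20.0: 98.3, 0
- alder (time / min: product / %, substrate / %): 1.33: 9.4, 89.2; 2.00: 14.7, 85.3; 4.00: 28.6, 71.1; 6.00: 41.4, 60.1; 10.0: 59.0, 39.7; 15.0: 77.1, 21.4
- larch (time / min: product / %, substrate / %): 1.00: 18.5, 82.4; 3.00: 48.3, 52.3; 6.00: 83.7, 16.5; 8.00: 93.3, 6.6; 12.0: 99.1, 0; 15.0: 99.9, 0.1

(each reading ± 1 percentage point)

- the set-up with the highest amount of product at the outlet or at the end, in percent of the substrate put in ("none" if the first two lie within 2 percentage points) (south-west / south / north-west / none)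
- amount of product at the outlet or at the end, in percent of the substrate put in, south-west
- amount of product at the outlet or at the end, in percent of the substrate put in, south
- amount of product at the outlet or at the end, in percent of the substrate put in, north-west

- the stated concentrations are those of everything mixed, before any reaction; amounts are the same in each set-up
- the earlier runs were read with a standard deviation of 1 percentage point
- the feed brings no volume worth counting
- the earlier runs were made in a closed, stirred flask

1. Amount of enzyme. If enzyme held its strength, time would scale inversely with it, and the alder flask would need 12.3 min. It needs longer, 15.0 min, though its reading stands 1.4 percentage points higher, about the scatter. So I assume first-order loss of enzyme (catalyst deactivation) with constant k. Equating the two flasks' enzyme-minutes, the fading counted to first order, I read k = 0.0426 min⁻¹.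

2. Time. In a closed flask, speed at a given substrate level goes with living enzyme, so product follows the fresh-enzyme time θ, the minutes of enzyme at 0.20 µM that a run has had. For south-west, θ = 13.5 min. The larch flask at 12.0 min has 14.1 min and reads 99.1%, so I expect south-west just below that.

3. Vessel. The north-west feed brings 0.0500 min⁻¹ of the charge, while the oak flask's first reading gives 0.106 min⁻¹. Faded to 42.7%, that speed is 0.0452 min⁻¹ at the end, less than the feed, so I expect substrate to gather late. I put south-west first and give the tank no figure.

The forecast says south-west, with 98.7%, 80% and 73% for south-west, south and north-west, holding that in the fed flask “substrate accumulates late as the enzyme fades”.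

The flasks give 99.5%, 81.0% and 75.7%, in the same order.

    substrate + enzyme → product + enzyme, rate k1*[substrate]*[enzyme]/(1 + ([substrate]/Km1)) (4.00 mM, k = 61000 L mol⁻¹ s⁻¹)
    enzyme → spent catalyst (k = 0.0380 min⁻¹)

South-west has half of its turnover up to 20 min behind it at 4.74 min, earlier than the enzyme's half-life of 18 min, and it ends with 0.509% substrate; the θ I reckoned for it, with the k read off the runs, is an estimate of 13.5 min. For a flask like south-west with 5.0 × 10⁻⁸ M of enzyme, the same k gives an estimated θ = 3.37 min, less than the 3.68 min it gives for the oak flask at 4.00 min, where 44.6% was read, and that flask ends at 40.8% product.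

Readings and results were computed for substances that don't exist, noise included.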